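The ratio I reckoned with was that of two logarithms of what remained in one flask at one time: x for the left-handed substrate and y for the right-handed one, each the logarithm of charge over remainder.

| flask | left-handed substrate | right-handed substrate | partner | protic impurity | catalyst | added ligand | remark | time |
|---|---|---|---|---|---|---|---|---|
| north-east | 0.20 M | 0.20 M | 0.60 M | 0.020 M | 0.15 mM | 1.7 mM | run made earlier |  |
| west | 0.20 M | 0.20 M | 0.60 M | 0.020 M | 0.60 mM | 1.7 mM | run made earlier |  |
| red | 0.20 M | 0.20 M | 0.600 M | 0.0200 M | 0.80 mM | 1.7 mM |  | 2.5 h |
| green | 0.20 M | 0.20 M | 0.600 M | 0.0200 M | 0.20 mM | 1.7 mM |  | 2.5 h |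

| run | time / h | right-handed substrate / % | left-handed substrate / % | left-handed product / % |
|---|---|---|---|---|
| north-east | 0.167 | 49.7 | 46.8 | 3.4 |
| north-east | 0.500 | 49.1 | 42.8 | 7.6 |
| north-east | 0.833 | 48.7 | 40.2 | 11.7 |
| north-east | 1.33 | 47.8 | 35.2 | 16.2 |
| north-east | 2.00 | 46.5 | 30.2 | 17.8 |
| north-east | 2.50 | 46.1 | 30.5 | 21.8 |
| west | 0.167 | 48.6 | 33.8 | 15.5 |
| west | 0.500 | 44.5 | 25.8 | 23.1 |
| west | 0.833 | 42.8 | 20.5 | 29.6 |
| west | 1.33 | 39.2 | 12.3 | 39.2 |
| west | 2.00 | 39.8 | 8.6 | 41.9 |
| west | 2.50 | 36.5 | 6.4 | 42.4 |

(standard deviation of a reading: 1 percentage point)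

* which of the two ends with the higher excess of right-handed substrate over left-handed substrate among what is left of the two ("neither" if they lie within 2 percentage points) (red / green / neither)
* excess of right-handed substrate over left-handed substrate among what is left of the two at the end, red
* excess of right-handed substrate over left-handed substrate among what is left of the two at the end, green

- catalyst is single-handed; left-handed substrate and right-handed substrate are mirror images of each other, charged as a racemate, each of them at the stated concentration
- the earlier runs were read with a standard deviation of 1 percentage point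
- an excess is the difference of the two amounts in percent of their sum
- an excess is below zero if the other one leads

These two numbers give the two remainders, and the excess needs nothing else. With a ratio of 1, the symmetric case, a racemate keeps an excess of zero, so that is the zero of the scale.

West ended at x = 2.06 and y = 0.315, which gave a reading of 6.53 for s, the selectivity factor, x over y. North-east, with a quarter of the catalyst, read 6.09, so I kept the west value. I took a slowing shared by both substrates to drop out of the ratio and left the early burst unexplained.

Scaled by catalyst, west's x gave 0.514 for north-east, where 0.494 was read, so I scaled it to the new flasks, at equal time: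

left = exp(−x), right = exp(−x/s), excess = (right − left)/(right + left)

red: x = 2.74, left 6.45 %, right 65.7 %, excess 82.1 %

green: x = 0.685, left 50.4 %, right 90.0 %, excess 28.2 %

The forecast named red, with 81 % (72 % to 88 %) for red, a little lower than my figure, and 28 % (22 % to 34 %) for green, and it said of the selectivity “so it does not depend on loading”.

The flasks gave 82.8 % for red and 30.5 % for green, so red ended higher.

    partner + catalyst + left-handed substrate → catalyst + left-handed product (k = 2.90 L² mol⁻² s⁻¹)
    partner + catalyst + right-handed substrate → catalyst + right-handed product (k = 0.410 L² mol⁻² s⁻¹)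
    partner + protic impurity → quenched reagent (k = 0.0440 L mol⁻¹ s⁻¹)
    catalyst + added ligand ⇌ idle complex (K = 1700 L mol⁻¹, k = 1.10 L mol⁻¹ s⁻¹)
    partner ⇌ dormant form (K = 0.120, k = 4.80 × 10⁻⁴ s⁻¹)

Red's left-handed substrate ended at 6.4 % of its charge, and s turns that into 65.6 % of the right-handed charge, where red held 68 %. The neighbouring flask is red with the catalyst at 0.320 mM. The same scaling gave it x = 1.10, left 33.4 %, right 84.5 % and an excess of 43.4 %. That flask ended with 32 % of the left-handed charge, 85 % of the right-handed charge and an excess of 45.5 %.

All runs stem from a simulated flask on assumed constants, and the scatter is random.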